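**Retrosynthetic overview**

1. The strategy rests on ring A: its C5/C6 catechol sits next to the C4 ketone, so in the ortho-quinone (C5=O, C6=O) C8a is the β-carbon of both the C5 carbonyl and the C4 ketone. The C8a–O1 bond is therefore made last, from a C8a–H, by oxidation, attack of the C2 hydroxyl and rearomatisation.
2. The open-chain (2R,3R)-anti α-methoxy-β-hydroxy aryl ketone is cut at C4–C4a into a Weinreb amide and the ortho-lithiated bis(MOM) ether of 3-methoxycatechol.
3. C2 and C3 are set together by an auxiliary-controlled anti glycolate aldol of an N-methoxyacetyl oxazolidinethione with O-benzylisovanillin.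
4. Rings A and B are bought as arenes; ring C is the only ring built (key step). The 3′-benzyl ether, which shields ring B during the oxidation, is removed last.

Key step: step 7

Remark: 3-(benzyloxy)-4-methoxybenzaldehyde and (S)-4-benzyl-1,3-oxazolidine-2-thione are taken as purchased materials (each is otherwise one step from isovanillin or L-phenylalaninol).

**Route**

Step 1
Reactants: 1 (S)-4-benzyl-1,3-oxazolidine-2-thione; 2 methoxyacetyl chloride
Product: 3 (S)-4-benzyl-3-(methoxyacetyl)-1,3-oxazolidine-2-thione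
Conditions: Et3N, DMAP (cat.), CH2Cl2, 0 °C to rt
Reagents that add atoms: none
Why: N-acylation of the oxazolidinethione nitrogen by the acid chloride (amine base, DMAP catalysis) gives the imide as the stable N-acyl isomer, and the auxiliary stereocentre is not involved.

Step 2
Reactants: 3 (S)-4-benzyl-3-(methoxyacetyl)-1,3-oxazolidine-2-thione; 4 3-(benzyloxy)-4-methoxybenzaldehyde
Product: 6 (4S)-4-benzyl-3-[(2R,3R)-3-[3-(benzyloxy)-4-methoxyphenyl]-3-hydroxy-2-methoxypropanoyl]-1,3-oxazolidine-2-thione, via trichlorotitanium (Z)-enolate 5 (not isolated)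
Conditions: TiCl4 (1.1 equiv), i-Pr2NEt (1.15 equiv), CH2Cl2, −78 °C; then 4 (2 equiv) precomplexed with TiCl4 (2 equiv), −78 °C; aq. NH4Cl
Reagents that add atoms: none
Why: Titanium-mediated anti-selective glycolate aldol: soft enolisation gives the (Z)-enolate, the aldehyde already bound to TiCl4 cannot enter a closed chair and reacts through an open transition state, and attack on the enolate face opposite the 4-benzyl group of the sulfur-chelated auxiliary should set C2 as R and the anti carbinol C3 as R.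

Step 3
Reactants: 6 (4S)-4-benzyl-3-[(2R,3R)-3-[3-(benzyloxy)-4-methoxyphenyl]-3-hydroxy-2-methoxypropanoyl]-1,3-oxazolidine-2-thione
Product: 7 (2R,3R)-3-[3-(benzyloxy)-4-methoxyphenyl]-3-hydroxy-N,2-dimethoxy-N-methylpropanamide
Conditions: MeNH(OMe)·HCl, imidazole, CH2Cl2, rt
Reagents that add atoms: N,O-dimethylhydroxylamine hydrochloride, CNOC.Cl
Why: Aminolysis of the activated N-acyl oxazolidinethione by N,O-dimethylhydroxylamine (imidazole as base) gives the Weinreb amide under near-neutral conditions that leave the aldol stereocentres and the free hydroxyl untouched, the auxiliary being released for reuse.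

Step 4
Reactants: 8 3-methoxycatechol
Product: 9 1-methoxy-2,3-bis(methoxymethoxy)benzene
Conditions: MOMCl (2.6 equiv), i-Pr2NEt, CH2Cl2, 0 °C to rt
Reagents that add atoms: chloromethyl methyl ether, COCCl
Why: Double O-alkylation of the catechol with chloromethyl methyl ether (Williamson-type, amine base) installs two MOM ethers that protect the phenols against organolithium reagents and direct the metalation of the next step.

Step 5
Reactants: 9 1-methoxy-2,3-bis(methoxymethoxy)benzene; 7 (2R,3R)-3-[3-(benzyloxy)-4-methoxyphenyl]-3-hydroxy-N,2-dimethoxy-N-methylpropanamide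
Product: 11 (2R,3R)-3-[3-(benzyloxy)-4-methoxyphenyl]-3-hydroxy-2-methoxy-1-[4-methoxy-2,3-bis(methoxymethoxy)phenyl]propan-1-one, via aryllithium 10 (not isolated)
Conditions: 9 (3.3 equiv), n-BuLi (3.0 equiv), TMEDA, THF, 0 °C; then 7, −78 °C; sat. aq. NH4Cl at −78 °C
Reagents that add atoms: none
Why: Directed ortho-metalation occurs next to the OMOM group at C4 of 9 (a stronger director than OMe), and the aryllithium adds to the Weinreb amide, whose hydroxyl is carried as the lithium alkoxide, to give a chelated tetrahedral adduct that collapses to the ketone only on cold quench, so neither over-addition nor epimerisation at the α-methoxy carbon is expected (Weinreb ketone synthesis).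

Step 6
Reactants: 11 (2R,3R)-3-[3-(benzyloxy)-4-methoxyphenyl]-3-hydroxy-2-methoxy-1-[4-methoxy-2,3-bis(methoxymethoxy)phenyl]propan-1-one
Product: 13 (2R,3R)-3-[3-(benzyloxy)-4-methoxyphenyl]-1-(2,3-dihydroxy-4-methoxyphenyl)-3-hydroxy-2-methoxypropan-1-one, via tris(trimethylsilyl) ether 12 (not isolated)
Conditions: TMSOTf (6 equiv), 2,2′-bipyridyl (9 equiv), MeCN, 0 °C to rt; then H2O, rt
Reagents that add atoms: none
Why: Aryl MOM ethers are cleaved by TMSOTf and 2,2′-bipyridyl through aryl silyl ethers under buffered aprotic conditions, the carbinol being silylated in passing instead of exposed to protic acid, so the electron-rich benzylic C–O bond is not ionised and water then frees catechol and alcohol with both stereocentres intact.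

Step 7
Reactants: 13 (2R,3R)-3-[3-(benzyloxy)-4-methoxyphenyl]-1-(2,3-dihydroxy-4-methoxyphenyl)-3-hydroxy-2-methoxypropan-1-one
Product: 15 (2R,3R)-2-[3-(benzyloxy)-4-methoxyphenyl]-5,6-dihydroxy-3,7-dimethoxy-2,3-dihydro-4H-chromen-4-one, via ortho-quinone 14 (not isolated)
Conditions: Ag2O (1.5 equiv), Na2SO4, CH2Cl2 (0.01 M), 0 °C to rt, dark; filter; aq. Na2S2O4 wash
Reagents that add atoms: none
Why: Proposed new method: Ag2O takes the acyl catechol of 13 to the ortho-quinone 14, in which C8a is the β-carbon of both the C5 quinone carbonyl (through C4a=C8a) and the C4 aryl ketone, and the C2 hydroxyl adds there; loss of the C8a proton then re-forms the aromatic 5,6-catechol. The closest known reaction types are the addition of nucleophiles to acylquinones at the ring carbon next to the acyl group and the intramolecular heteroatom addition to ortho-quinones (dopaquinone to cyclodopa); what is new is a secondary alcohol closing a chromanone ring at C8a of an acyl ortho-quinone. Ring C closes in a 6-endo-trig mode (O1 onto C8a of the endocyclic C4a=C8a bond). No stereocentre is formed: C2 keeps its configuration because its C–O bond is never broken (its oxygen is the nucleophile), and C3 is not enolised under the neutral heterogeneous oxidant. The step needs attack at C8a and not at C8 or C7, which is secured by the tether (only C8a gives a six-membered ring), by the double activation of C8a and by the 7-methoxy group that makes C7=C8 a vinylogous ester; it also needs oxidation of ring A only, which the benzyl ether on the ring B phenol secures, while hemiketal formation at C5 is reversible and drains into the aromatised product. Because 15 is more easily oxidised than 13, any product quinone is returned to the catechol by the Na2S2O4 wash.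

Step 8
Reactants: 15 (2R,3R)-2-[3-(benzyloxy)-4-methoxyphenyl]-5,6-dihydroxy-3,7-dimethoxy-2,3-dihydro-4H-chromen-4-one
Product: 16 (2R,3R)-5,6-dihydroxy-2-(3-hydroxy-4-methoxyphenyl)-3,7-dimethoxy-2,3-dihydro-4H-chromen-4-one
Conditions: H2 (1 atm), 10% Pd/C, EtOAc, rt
Reagents that add atoms: none
Why: Hydrogenolysis of the aryl benzyl ether over Pd/C is fast under neutral conditions and, stopped at one equivalent of H2, should leave the cyclic benzylic C2–O1 ether, the hydrogen-bonded aryl ketone and both stereocentres untouched.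

**Compound list**

1 | (S)-4-benzyl-1,3-oxazolidine-2-thione | S=C1OC[C@H](Cc2ccccc2)N1 | starting material
2 | methoxyacetyl chloride | COCC(Cl)=O | starting material
3 | (S)-4-benzyl-3-(methoxyacetyl)-1,3-oxazolidine-2-thione | COCC(=O)N1[C@@H](Cc2ccccc2)COC1=S | intermediate
4 | 3-(benzyloxy)-4-methoxybenzaldehyde | COc1ccc(C=O)cc1OCc1ccccc1 | starting material
5 | trichlorotitanium (Z)-enolate of 3 | CO/C=C(\O[Ti](Cl)(Cl)Cl)N1[C@@H](Cc2ccccc2)COC1=S | intermediate
6 | (4S)-4-benzyl-3-[(2R,3R)-3-[3-(benzyloxy)-4-methoxyphenyl]-3-hydroxy-2-methoxypropanoyl]-1,3-oxazolidine-2-thione | COc1ccc([C@@H](O)[C@@H](OC)C(=O)N2[C@@H](Cc3ccccc3)COC2=S)cc1OCc1ccccc1 | intermediate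
7 | (2R,3R)-3-[3-(benzyloxy)-4-methoxyphenyl]-3-hydroxy-N,2-dimethoxy-N-methylpropanamide | COc1ccc([C@@H](O)[C@@H](OC)C(=O)N(C)OC)cc1OCc1ccccc1 | intermediate
8 | 3-methoxycatechol | COc1cccc(O)c1O | starting material
9 | 1-methoxy-2,3-bis(methoxymethoxy)benzene | COCOc1cccc(OC)c1OCOC | intermediate
10 | [4-methoxy-2,3-bis(methoxymethoxy)phenyl]lithium | [Li]c1ccc(OC)c(OCOC)c1OCOC | intermediate
11 | (2R,3R)-3-[3-(benzyloxy)-4-methoxyphenyl]-3-hydroxy-2-methoxy-1-[4-methoxy-2,3-bis(methoxymethoxy)phenyl]propan-1-one | COc1ccc([C@@H](O)[C@@H](OC)C(=O)c2ccc(OC)c(OCOC)c2OCOC)cc1OCc1ccccc1 | intermediate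
12 | (2R,3R)-3-[3-(benzyloxy)-4-methoxyphenyl]-2-methoxy-1-[4-methoxy-2,3-bis(trimethylsilyloxy)phenyl]-3-(trimethylsilyloxy)propan-1-one | COc1ccc([C@@H](O[Si](C)(C)C)[C@@H](OC)C(=O)c2ccc(OC)c(O[Si](C)(C)C)c2O[Si](C)(C)C)cc1OCc1ccccc1 | intermediate
13 | (2R,3R)-3-[3-(benzyloxy)-4-methoxyphenyl]-1-(2,3-dihydroxy-4-methoxyphenyl)-3-hydroxy-2-methoxypropan-1-one | COc1ccc([C@@H](O)[C@@H](OC)C(=O)c2ccc(OC)c(O)c2O)cc1OCc1ccccc1 | intermediate
14 | 3-[(2R,3R)-3-[3-(benzyloxy)-4-methoxyphenyl]-3-hydroxy-2-methoxypropanoyl]-6-methoxycyclohexa-3,5-diene-1,2-dione | COc1ccc([C@@H](O)[C@@H](OC)C(=O)C2=CC=C(OC)C(=O)C2=O)cc1OCc1ccccc1 | intermediate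
15 | (2R,3R)-2-[3-(benzyloxy)-4-methoxyphenyl]-5,6-dihydroxy-3,7-dimethoxy-2,3-dihydro-4H-chromen-4-one | COc1ccc([C@H]2Oc3cc(OC)c(O)c(O)c3C(=O)[C@@H]2OC)cc1OCc1ccccc1 | intermediate
16 | (2R,3R)-5,6-dihydroxy-2-(3-hydroxy-4-methoxyphenyl)-3,7-dimethoxy-2,3-dihydro-4H-chromen-4-one | COc1ccc([C@H]2Oc3cc(OC)c(O)c(O)c3C(=O)[C@@H]2OC)cc1O | target

**Step count**

Total steps: 8. Longest linear sequence: 7 steps (steps 1, 2, 3, 5, 6, 7, 8).

**Steps most likely to fail**

Step 7 (proposed new method). The ortho-quinone may be consumed by intermolecular addition and oligomerisation, or the aldol may fragment by retro-aldol on the basic silver surface, before the secondary hydroxyl closes onto C8a. The fallback forms the same C8a–O1 bond by a known intramolecular nucleophilic aromatic substitution; it sets out from 7 and comes back at 15. Purchased 4-fluoro-2-methoxyphenol is ortho-formylated (MgCl2, Et3N, paraformaldehyde, MeCN, reflux) to 5-fluoro-2-hydroxy-3-methoxybenzaldehyde F1. Dakin oxidation (H2O2, NaOH) gives 5-fluoro-3-methoxybenzene-1,2-diol F2, and MOMCl with i-Pr2NEt gives 5-fluoro-1-methoxy-2,3-bis(methoxymethoxy)benzene F3. Lithiation between fluorine and the OMOM group (n-BuLi, THF, −78 °C) gives [6-fluoro-4-methoxy-2,3-bis(methoxymethoxy)phenyl]lithium F4, which adds to 7 as in step 5 to give (2R,3R)-3-[3-(benzyloxy)-4-methoxyphenyl]-1-[6-fluoro-4-methoxy-2,3-bis(methoxymethoxy)phenyl]-3-hydroxy-2-methoxypropan-1-one F5. The C2 alkoxide then displaces the fluoride ortho to the ketone (Cs2CO3, DMF, rt to 50 °C), with C2 retained, to give (2R,3R)-2-[3-(benzyloxy)-4-methoxyphenyl]-3,7-dimethoxy-5,6-bis(methoxymethoxy)-2,3-dihydro-4H-chromen-4-one F6. HCl in MeOH, now safe because no free benzylic alcohol remains, removes the MOM groups to give 15.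

Step 2. The anti selectivity may erode through leakage into closed transition states, addition may occur on the other enolate face, or the electron-rich benzylic titanium alkoxide may ionise in the excess TiCl4. The fallback replaces the stoichiometric titanium enolate and open transition state by a magnesium-catalysed silylative anti-aldol through a closed boat on an oxazolidinone; it sets out from 4 and comes back at 7. Purchased (S)-4-benzyl-1,3-oxazolidin-2-one is acylated with 2 (n-BuLi, THF, −78 °C) to (S)-4-benzyl-3-(methoxyacetyl)-1,3-oxazolidin-2-one F7. Reaction with 4 (MgCl2 20 mol %, Et3N, TMSCl, EtOAc, rt) should give the anti adduct as its silyl ether, (4S)-4-benzyl-3-[(2R,3R)-3-[3-(benzyloxy)-4-methoxyphenyl]-2-methoxy-3-(trimethylsilyloxy)propanoyl]-1,3-oxazolidin-2-one F8. TFA in MeOH converts it to (4S)-4-benzyl-3-[(2R,3R)-3-[3-(benzyloxy)-4-methoxyphenyl]-3-hydroxy-2-methoxypropanoyl]-1,3-oxazolidin-2-one F9, and AlMe3 with MeNH(OMe)·HCl in CH2Cl2 gives 7.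

Step 5. Proton transfer (deprotonation at the α-methoxy carbon of the amide) or retro-aldol cleavage of the lithium aldolate on quench may outrun addition of the hindered aryllithium to the amide. The fallback changes the electrophile to an aldehyde with the carbinol protected and oxidises afterwards; it sets out from 7 and comes back at 11. TESCl and imidazole give (2R,3R)-3-[3-(benzyloxy)-4-methoxyphenyl]-N,2-dimethoxy-N-methyl-3-(triethylsilyloxy)propanamide F10, and i-Bu2AlH (THF, −78 °C) gives (2R,3R)-3-[3-(benzyloxy)-4-methoxyphenyl]-2-methoxy-3-(triethylsilyloxy)propanal F11. Addition of 10 at −78 °C gives 3-[3-(benzyloxy)-4-methoxyphenyl]-2-methoxy-1-[4-methoxy-2,3-bis(methoxymethoxy)phenyl]-3-(triethylsilyloxy)propan-1-ol as a mixture of C1 epimers F12. Dess–Martin periodinane (NaHCO3, CH2Cl2) gives (2R,3R)-3-[3-(benzyloxy)-4-methoxyphenyl]-2-methoxy-1-[4-methoxy-2,3-bis(methoxymethoxy)phenyl]-3-(triethylsilyloxy)propan-1-one F13, and HF·pyridine in THF at 0 °C removes the silyl group to give 11.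

**Further compounds**

F1 | step 7 | 5-fluoro-2-hydroxy-3-methoxybenzaldehyde | COc1cc(F)cc(C=O)c1O
F2 | step 7 | 5-fluoro-3-methoxybenzene-1,2-diol | COc1cc(F)cc(O)c1O
F3 | step 7 | 5-fluoro-1-methoxy-2,3-bis(methoxymethoxy)benzene | COCOc1cc(F)cc(OC)c1OCOC
F4 | step 7 | [6-fluoro-4-methoxy-2,3-bis(methoxymethoxy)phenyl]lithium | [Li]c1c(F)cc(OC)c(OCOC)c1OCOC
F5 | step 7 | (2R,3R)-3-[3-(benzyloxy)-4-methoxyphenyl]-1-[6-fluoro-4-methoxy-2,3-bis(methoxymethoxy)phenyl]-3-hydroxy-2-methoxypropan-1-one | COc1ccc([C@@H](O)[C@@H](OC)C(=O)c2c(F)cc(OC)c(OCOC)c2OCOC)cc1OCc1ccccc1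
F6 | step 7 | (2R,3R)-2-[3-(benzyloxy)-4-methoxyphenyl]-3,7-dimethoxy-5,6-bis(methoxymethoxy)-2,3-dihydro-4H-chromen-4-one | COc1ccc([C@H]2Oc3cc(OC)c(OCOC)c(OCOC)c3C(=O)[C@@H]2OC)cc1OCc1ccccc1
F7 | step 2 | (S)-4-benzyl-3-(methoxyacetyl)-1,3-oxazolidin-2-one | COCC(=O)N1[C@@H](Cc2ccccc2)COC1=O
F8 | step 2 | (4S)-4-benzyl-3-[(2R,3R)-3-[3-(benzyloxy)-4-methoxyphenyl]-2-methoxy-3-(trimethylsilyloxy)propanoyl]-1,3-oxazolidin-2-one | COc1ccc([C@@H](O[Si](C)(C)C)[C@@H](OC)C(=O)N2[C@@H](Cc3ccccc3)COC2=O)cc1OCc1ccccc1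
F9 | step 2 | (4S)-4-benzyl-3-[(2R,3R)-3-[3-(benzyloxy)-4-methoxyphenyl]-3-hydroxy-2-methoxypropanoyl]-1,3-oxazolidin-2-one | COc1ccc([C@@H](O)[C@@H](OC)C(=O)N2[C@@H](Cc3ccccc3)COC2=O)cc1OCc1ccccc1
F10 | step 5 | (2R,3R)-3-[3-(benzyloxy)-4-methoxyphenyl]-N,2-dimethoxy-N-methyl-3-(triethylsilyloxy)propanamide | COc1ccc([C@@H](O[Si](CC)(CC)CC)[C@@H](OC)C(=O)N(C)OC)cc1OCc1ccccc1
F11 | step 5 | (2R,3R)-3-[3-(benzyloxy)-4-methoxyphenyl]-2-methoxy-3-(triethylsilyloxy)propanal | COc1ccc([C@@H](O[Si](CC)(CC)CC)[C@@H](OC)C=O)cc1OCc1ccccc1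
F12 | step 5 | 3-[3-(benzyloxy)-4-methoxyphenyl]-2-methoxy-1-[4-methoxy-2,3-bis(methoxymethoxy)phenyl]-3-(triethylsilyloxy)propan-1-ol (C1 epimers; C2 and C3 as in 7) | COc1ccc([C@@H](O[Si](CC)(CC)CC)[C@@H](OC)C(O)c2ccc(OC)c(OCOC)c2OCOC)cc1OCc1ccccc1
F13 | step 5 | (2R,3R)-3-[3-(benzyloxy)-4-methoxyphenyl]-2-methoxy-1-[4-methoxy-2,3-bis(methoxymethoxy)phenyl]-3-(triethylsilyloxy)propan-1-one | COc1ccc([C@@H](O[Si](CC)(CC)CC)[C@@H](OC)C(=O)c2ccc(OC)c(OCOC)c2OCOC)cc1OCc1ccccc1
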